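**Retrosynthetic overview**
- The target comes from its bis(TBS) ether by desilylation only; ring C and both stereocentres are already in place.
- Ring C (O1–C2 bond) comes from a catalyst-controlled oxa-Michael closure of a 2'-hydroxy-α-aryl chalcone; C3 settles trans to C2 by enolisation.
- Rings A and E come from a twofold Diels–Alder benzannulation of a bis(ethynyl ketone) with 1-methoxy-1,3-bis(trimethylsilyloxy)buta-1,3-diene. The 2-hydroxyl this unveils closes ring C in the same pot (order: rings A and E together, then ring C).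
- The bis(ethynyl ketone) comes from a bis(morpholine amide) and HC≡CMgBr; its α-aryl acrylic arm comes from an isoaurone (2-coumaranone plus 4-acetoxybenzaldehyde) and its cinnamoyl arm from a Heck coupling.
- Rings B and D are bought as benzene building blocks.

Assumption: the squaramide pseudo-enantiomer (quinine- or quinidine-derived) that furnishes the 2R series is the one used, and all five starting materials are taken as catalogue compounds.

**Route**

Step 1
Reactants: 1 (5-bromo-2-hydroxyphenyl)acetic acid; 2 4-acryloylmorpholine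
Product: 3 {2-hydroxy-5-[(1E)-3-(morpholin-4-yl)-3-oxoprop-1-en-1-yl]phenyl}acetic acid
Conditions: Pd(OAc)2 (2 mol %), P(o-tol)3 (5 mol %), Et3N (3 equiv), DMF, 100 °C; dilute HCl work-up
Reagents that add atoms: none
Why: Mizoroki–Heck coupling of the aryl bromide para to the phenol gives the (E)-cinnamoyl morpholine amide, a stable acyl donor for the later ketone synthesis; no stereocentre is formed.

Step 2
Reactants: 3 {2-hydroxy-5-[(1E)-3-(morpholin-4-yl)-3-oxoprop-1-en-1-yl]phenyl}acetic acid; 4 4-formylphenyl acetate (4-acetoxybenzaldehyde)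
Product: 6 4-{(E)-[5-[(1E)-3-(morpholin-4-yl)-3-oxoprop-1-en-1-yl]-2-oxo-1-benzofuran-3(2H)-ylidene]methyl}phenyl acetate, via 2-coumaranone lactone 5 (not isolated)
Conditions: Ac2O (4 equiv), Et3N (2 equiv), toluene, 100 °C
Reagents that add atoms: none
Why: Perkin–Oglialoro-type condensation, in which acetic anhydride lactonises the 2-hydroxyphenylacetic acid to the C–H acidic 2-coumaranone and this undergoes Knoevenagel condensation with the aldehyde to the thermodynamically preferred (E)-isoaurone (aryl anti to the lactone carbonyl); no stereocentre is formed.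

Step 3
Reactants: 6 4-{(E)-[5-[(1E)-3-(morpholin-4-yl)-3-oxoprop-1-en-1-yl]-2-oxo-1-benzofuran-3(2H)-ylidene]methyl}phenyl acetate
Product: 8 (2E)-2-{2-[(tert-butyldimethylsilyl)oxy]-5-[(1E)-3-(morpholin-4-yl)-3-oxoprop-1-en-1-yl]phenyl}-3-{4-[(tert-butyldimethylsilyl)oxy]phenyl}-1-(morpholin-4-yl)prop-2-en-1-one, via diphenol bis-amide 7 (not isolated)
Conditions: morpholine (3 equiv), THF, 40 °C; concentrate; then TBSCl (2.5 equiv), imidazole (4 equiv), DMF, 23 °C
Reagents that add atoms: morpholine (C1COCCN1); tert-butyldimethylsilyl chloride, TBSCl (CC(C)(C)[Si](C)(C)Cl)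
Why: Aminolysis of the aryl ester lactone by morpholine gives the α-aryl acrylic morpholine amide with the alkene geometry kept (any aza-Michael adduct reverts), the aryl acetate is cleaved by the same amine, and silylation then masks both phenols; no stereocentre is formed.

Step 4
Reactants: 8 (2E)-2-{2-[(tert-butyldimethylsilyl)oxy]-5-[(1E)-3-(morpholin-4-yl)-3-oxoprop-1-en-1-yl]phenyl}-3-{4-[(tert-butyldimethylsilyl)oxy]phenyl}-1-(morpholin-4-yl)prop-2-en-1-one; 9 ethynylmagnesium bromide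
Product: 10 (1E)-1-{4-[(tert-butyldimethylsilyl)oxy]phenyl}-2-{2-[(tert-butyldimethylsilyl)oxy]-5-[(1E)-3-oxopent-1-en-4-yn-1-yl]phenyl}pent-1-en-4-yn-3-one
Conditions: HC≡CMgBr (3 equiv, 0.5 M in THF), THF, −20 to 0 °C; sat. aq. NH4Cl
Reagents that add atoms: none
Why: Weinreb-type acyl substitution of the two morpholine amides by the alkynyl Grignard reagent stops at the ketone stage because the magnesium-bound tetrahedral adducts survive until the quench, so both terminal ynones are released only on work-up; no stereocentre is formed.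

Step 5
Reactants: 10 (1E)-1-{4-[(tert-butyldimethylsilyl)oxy]phenyl}-2-{2-[(tert-butyldimethylsilyl)oxy]-5-[(1E)-3-oxopent-1-en-4-yn-1-yl]phenyl}pent-1-en-4-yn-3-one; 11 1-methoxy-1,3-bis(trimethylsilyloxy)buta-1,3-diene
Product: 15 (2R,3S)-3-{2-[(tert-butyldimethylsilyl)oxy]-5-[(1E)-3-(2,4-dihydroxyphenyl)-3-oxoprop-1-en-1-yl]phenyl}-2-{4-[(tert-butyldimethylsilyl)oxy]phenyl}-7-hydroxy-2,3-dihydro-4H-chromen-4-one, via twofold cycloadduct 12 (not isolated), via tetrakis(trimethylsilyl) ether 13 (not isolated), via free 2'-hydroxy bis-enone 14 (not isolated)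
Conditions: 11 (2.1 equiv), toluene, 60 °C; then −20 °C, MeOH (8 equiv), 3-{[3,5-bis(trifluoromethyl)phenyl]amino}-4-{[(6-methoxyquinolin-4-yl)(5-ethenylquinuclidin-2-yl)methyl]amino}cyclobut-3-ene-1,2-dione (10 mol %; 9-epi-quinine or 9-epi-quinidine series, the pseudo-enantiomer that gives 15), −20 to 0 °C
Reagents that add atoms: none
Why: Proposed new method: the two terminal ynones are the most electron-poor π-systems and should each undergo regioselective [4+2] cycloaddition with the 1,1,3-trioxygenated diene (its CH2 terminus bonding to the alkyne β-carbon), the adducts aromatise by loss of methanol to 2,4-bis(silyloxy)aryl ketones (rings A and E), methanolysis of the O–Si bonds then frees the 2-hydroxyl groups only in the presence of the bifunctional squaramide, which steers the 6-endo oxa-Michael attack of the ring A phenol onto the α-aryl enone to set C2 as R while C3 equilibrates through the enol to the trans (3S) isomer and the deactivated, hydrogen-bonded chalcone arm stays open; the closest known reaction types are the Diels–Alder benzannulation of 1-oxygenated 3-silyloxybutadienes with alkynones and the cinchona thiourea-catalysed oxa-Michael cyclisation of activated 2'-hydroxychalcones to flavanones.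

Step 6
Reactants: 15 (2R,3S)-3-{2-[(tert-butyldimethylsilyl)oxy]-5-[(1E)-3-(2,4-dihydroxyphenyl)-3-oxoprop-1-en-1-yl]phenyl}-2-{4-[(tert-butyldimethylsilyl)oxy]phenyl}-7-hydroxy-2,3-dihydro-4H-chromen-4-one
Product: 16 (2R,3S)-3-{5-[(1E)-3-(2,4-dihydroxyphenyl)-3-oxoprop-1-en-1-yl]-2-hydroxyphenyl}-7-hydroxy-2-(4-hydroxyphenyl)-2,3-dihydro-4H-chromen-4-one
Conditions: Et3N·3HF (6 equiv), MeCN–THF, 0 to 23 °C
Reagents that add atoms: none
Why: Fluoride-mediated desilylation of the two aryl silyl ethers under buffered, non-basic conditions leaves the base-sensitive C2 and C3 stereocentres and the chalcone untouched.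

**Compound list**
1 | (5-bromo-2-hydroxyphenyl)acetic acid | OC(=O)Cc1cc(Br)ccc1O | starting material
2 | 4-acryloylmorpholine | C=CC(=O)N1CCOCC1 | starting material
3 | {2-hydroxy-5-[(1E)-3-(morpholin-4-yl)-3-oxoprop-1-en-1-yl]phenyl}acetic acid | OC(=O)Cc1cc(/C=C/C(=O)N2CCOCC2)ccc1O | intermediate
4 | 4-formylphenyl acetate | CC(=O)Oc1ccc(C=O)cc1 | starting material
5 | 5-[(1E)-3-(morpholin-4-yl)-3-oxoprop-1-en-1-yl]-1-benzofuran-2(3H)-one (not isolated) | O=C1Cc2cc(/C=C/C(=O)N3CCOCC3)ccc2O1 | intermediate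
6 | 4-{(E)-[5-[(1E)-3-(morpholin-4-yl)-3-oxoprop-1-en-1-yl]-2-oxo-1-benzofuran-3(2H)-ylidene]methyl}phenyl acetate | CC(=O)Oc1ccc(/C=C2/C(=O)Oc3ccc(/C=C/C(=O)N4CCOCC4)cc32)cc1 | intermediate
7 | (2E)-2-{2-hydroxy-5-[(1E)-3-(morpholin-4-yl)-3-oxoprop-1-en-1-yl]phenyl}-3-(4-hydroxyphenyl)-1-(morpholin-4-yl)prop-2-en-1-one (not isolated) | O=C(/C=C/c1ccc(O)c(/C(C(=O)N2CCOCC2)=C\c2ccc(O)cc2)c1)N1CCOCC1 | intermediate
8 | (2E)-2-{2-[(tert-butyldimethylsilyl)oxy]-5-[(1E)-3-(morpholin-4-yl)-3-oxoprop-1-en-1-yl]phenyl}-3-{4-[(tert-butyldimethylsilyl)oxy]phenyl}-1-(morpholin-4-yl)prop-2-en-1-one | O=C(/C=C/c1ccc(O[Si](C)(C)C(C)(C)C)c(/C(C(=O)N2CCOCC2)=C\c2ccc(O[Si](C)(C)C(C)(C)C)cc2)c1)N1CCOCC1 | intermediate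
9 | ethynylmagnesium bromide | C#C[Mg]Br | starting material
10 | (1E)-1-{4-[(tert-butyldimethylsilyl)oxy]phenyl}-2-{2-[(tert-butyldimethylsilyl)oxy]-5-[(1E)-3-oxopent-1-en-4-yn-1-yl]phenyl}pent-1-en-4-yn-3-one | C#CC(=O)/C=C/c1ccc(O[Si](C)(C)C(C)(C)C)c(/C(C(=O)C#C)=C\c2ccc(O[Si](C)(C)C(C)(C)C)cc2)c1 | intermediate
11 | 1-methoxy-1,3-bis(trimethylsilyloxy)buta-1,3-diene | C=C(O[Si](C)(C)C)C=C(OC)O[Si](C)(C)C | starting material
12 | twofold Diels–Alder adduct of 10, each ethynyl ketone now a 6-methoxy-4,6-bis[(trimethylsilyl)oxy]cyclohexa-1,4-dien-1-yl ketone (two ketal centres undefined; not isolated) | COC1(O[Si](C)(C)C)C=C(O[Si](C)(C)C)CC=C1C(=O)/C=C/c1ccc(O[Si](C)(C)C(C)(C)C)c(/C(C(=O)C2=CCC(O[Si](C)(C)C)=CC2(OC)O[Si](C)(C)C)=C\c2ccc(O[Si](C)(C)C(C)(C)C)cc2)c1 | intermediate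
13 | (2E)-1-{2,4-bis[(trimethylsilyl)oxy]phenyl}-2-{5-[(1E)-3-{2,4-bis[(trimethylsilyl)oxy]phenyl}-3-oxoprop-1-en-1-yl]-2-[(tert-butyldimethylsilyl)oxy]phenyl}-3-{4-[(tert-butyldimethylsilyl)oxy]phenyl}prop-2-en-1-one (not isolated) | C[Si](C)(C)Oc1ccc(C(=O)/C=C/c2ccc(O[Si](C)(C)C(C)(C)C)c(/C(C(=O)c3ccc(O[Si](C)(C)C)cc3O[Si](C)(C)C)=C\c3ccc(O[Si](C)(C)C(C)(C)C)cc3)c2)c(O[Si](C)(C)C)c1 | intermediate
14 | (2E)-1-(2,4-dihydroxyphenyl)-2-{2-[(tert-butyldimethylsilyl)oxy]-5-[(1E)-3-(2,4-dihydroxyphenyl)-3-oxoprop-1-en-1-yl]phenyl}-3-{4-[(tert-butyldimethylsilyl)oxy]phenyl}prop-2-en-1-one (not isolated) | O=C(/C=C/c1ccc(O[Si](C)(C)C(C)(C)C)c(/C(C(=O)c2ccc(O)cc2O)=C\c2ccc(O[Si](C)(C)C(C)(C)C)cc2)c1)c1ccc(O)cc1O | intermediate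
15 | (2R,3S)-3-{2-[(tert-butyldimethylsilyl)oxy]-5-[(1E)-3-(2,4-dihydroxyphenyl)-3-oxoprop-1-en-1-yl]phenyl}-2-{4-[(tert-butyldimethylsilyl)oxy]phenyl}-7-hydroxy-2,3-dihydro-4H-chromen-4-one | O=C(/C=C/c1ccc(O[Si](C)(C)C(C)(C)C)c([C@@H]2C(=O)c3ccc(O)cc3O[C@H]2c2ccc(O[Si](C)(C)C(C)(C)C)cc2)c1)c1ccc(O)cc1O | intermediate
16 | (2R,3S)-3-{5-[(1E)-3-(2,4-dihydroxyphenyl)-3-oxoprop-1-en-1-yl]-2-hydroxyphenyl}-7-hydroxy-2-(4-hydroxyphenyl)-2,3-dihydro-4H-chromen-4-one (trans) | O=C(/C=C/c1ccc(O)c([C@@H]2C(=O)c3ccc(O)cc3O[C@H]2c2ccc(O)cc2)c1)c1ccc(O)cc1O | target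

**Step count**
Total steps: 6. Longest linear sequence: 6 (1 → 3 → 6 → 8 → 10 → 15 → 16).

**Three steps most likely to fail, each with a fallback**

Step 5 (benzannulation and asymmetric ring closure in one pot). The risks are incomplete or misdirected cycloaddition at the hindered α-aryl ynone and low enantioselectivity in the presence of methanol and silyl by-products. The fallback gives up the benzannulation and brings both resorcinol rings in preformed. It sets out from 8. 4-Bromoresorcinol is protected (MOMCl, iPr2NEt) as 1-bromo-2,4-bis(methoxymethoxy)benzene F1. Bromine–lithium exchange (n-BuLi, THF, −78 °C) gives [2,4-bis(methoxymethoxy)phenyl]lithium F2. Two equivalents of F2 add to the two morpholine amides of 8 to give (2E)-1-[2,4-bis(methoxymethoxy)phenyl]-2-{5-[(1E)-3-[2,4-bis(methoxymethoxy)phenyl]-3-oxoprop-1-en-1-yl]-2-[(tert-butyldimethylsilyl)oxy]phenyl}-3-{4-[(tert-butyldimethylsilyl)oxy]phenyl}prop-2-en-1-one F3. ZnBr2 with n-PrSH (CH2Cl2, 0 °C) removes the four MOM groups without touching the TBS ethers and gives 14. This is closed with the same squaramide in dry toluene, so the fallback comes back to the route at 15.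

Step 4 (double alkynylation). The risks are sluggish addition to the hindered α-aryl acrylamide, bridging by the acetylene bis-Grignard species, and decomposition of the bis(ethynyl ketone). The fallback goes through the aldehyde oxidation level and sets out from 8. Cp2Zr(H)Cl (2.5 equiv, THF, 23 °C) reduces both amides to the dialdehyde (2E)-3-{4-[(tert-butyldimethylsilyl)oxy]-3-[(1E)-1-{4-[(tert-butyldimethylsilyl)oxy]phenyl}-3-oxoprop-1-en-2-yl]phenyl}prop-2-enal F4. HC≡CMgBr (THF, −78 °C) adds 1,2 to both aldehydes to give (1E)-1-{4-[(tert-butyldimethylsilyl)oxy]phenyl}-2-{2-[(tert-butyldimethylsilyl)oxy]-5-[(1E)-3-hydroxypent-1-en-4-yn-1-yl]phenyl}pent-1-en-4-yn-3-ol F5 as a diastereomer mixture. MnO2 (CH2Cl2, 23 °C) oxidises both doubly activated alcohols, and the fallback comes back to the route at 10.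

Step 3 (lactone aminolysis and silylation). The risks are a persistent aza-Michael adduct of morpholine on the isoaurone and scrambling of the alkene geometry. The fallback replaces aminolysis by hydrolysis and amide coupling and sets out from 6. LiOH (THF–water, 0 °C, then dilute HCl) opens the lactone and cleaves the acetate to give (2E)-2-{2-hydroxy-5-[(1E)-3-(morpholin-4-yl)-3-oxoprop-1-en-1-yl]phenyl}-3-(4-hydroxyphenyl)prop-2-enoic acid F6. Coupling with morpholine (EDC·HCl, HOBt, DMF) gives 7, where the fallback comes back to the route; 7 is silylated as in step 3 to 8.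

Further compounds
F1 | step 5 | 1-bromo-2,4-bis(methoxymethoxy)benzene | COCOc1ccc(Br)c(OCOC)c1
F2 | step 5 | [2,4-bis(methoxymethoxy)phenyl]lithium | [Li]c1ccc(OCOC)cc1OCOC
F3 | step 5 | (2E)-1-[2,4-bis(methoxymethoxy)phenyl]-2-{5-[(1E)-3-[2,4-bis(methoxymethoxy)phenyl]-3-oxoprop-1-en-1-yl]-2-[(tert-butyldimethylsilyl)oxy]phenyl}-3-{4-[(tert-butyldimethylsilyl)oxy]phenyl}prop-2-en-1-one | COCOc1ccc(C(=O)/C=C/c2ccc(O[Si](C)(C)C(C)(C)C)c(/C(C(=O)c3ccc(OCOC)cc3OCOC)=C\c3ccc(O[Si](C)(C)C(C)(C)C)cc3)c2)c(OCOC)c1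
F4 | step 4 | (2E)-3-{4-[(tert-butyldimethylsilyl)oxy]-3-[(1E)-1-{4-[(tert-butyldimethylsilyl)oxy]phenyl}-3-oxoprop-1-en-2-yl]phenyl}prop-2-enal | O=C/C=C/c1ccc(O[Si](C)(C)C(C)(C)C)c(/C(C=O)=C\c2ccc(O[Si](C)(C)C(C)(C)C)cc2)c1
F5 | step 4 | (1E)-1-{4-[(tert-butyldimethylsilyl)oxy]phenyl}-2-{2-[(tert-butyldimethylsilyl)oxy]-5-[(1E)-3-hydroxypent-1-en-4-yn-1-yl]phenyl}pent-1-en-4-yn-3-ol (carbinol centres undefined) | C#CC(O)/C=C/c1ccc(O[Si](C)(C)C(C)(C)C)c(/C(C(O)C#C)=C\c2ccc(O[Si](C)(C)C(C)(C)C)cc2)c1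
F6 | step 3 | (2E)-2-{2-hydroxy-5-[(1E)-3-(morpholin-4-yl)-3-oxoprop-1-en-1-yl]phenyl}-3-(4-hydroxyphenyl)prop-2-enoic acid | O=C(/C=C/c1ccc(O)c(/C(C(=O)O)=C\c2ccc(O)cc2)c1)N1CCOCC1
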